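**Retrosynthetic overview**
- The furan, the only ring, is closed late by Paal–Knorr cyclodehydration of a 1,4-diketone ester (methyl 15-methyl-14,17-dioxodocosanoate); ester hydrolysis is the last step.
- The 1,4-diketone comes from Nef unmasking of a γ-nitro ketone.
- Key C16–C17 bond: intermolecular Michael addition of the nitronate of 1-nitrohexane to the isopropenyl ketone methyl 15-methyl-14-oxohexadec-15-enoate.
- The enone comes from the Weinreb amide of monomethyl tetradecanedioate and isopropenylmagnesium bromide; the half ester comes from tetradecanedioic acid.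

Assumption: the target has no stereocentre, so there is no enantiomer to select; the stereocentres that appear in some intermediates form unselectively and are erased when the furan forms.

**Step 1**
Reactants: 1 tetradecanedioic acid
Product: 2 dimethyl tetradecanedioate
Conditions: MeOH (solvent), H2SO4 (cat.), reflux, 12 h
Reagents that add atoms: methanol, CO
Why: Fischer esterification in a large excess of methanol drives both carboxyl groups to the methyl ester; no stereocentre is involved.

**Step 2**
Reactants: 2 dimethyl tetradecanedioate
Product: 4 14-methoxy-14-oxotetradecanoic acid, via barium half-ester salt 3 (not isolated)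
Conditions: Ba(OH)2 (0.5 equiv), dry MeOH, rt, 24 h; then 2 M HCl, Et2O, 0 °C
Reagents that add atoms: barium hydroxide, [Ba+2].[OH-].[OH-]
Why: Half-saponification with one hydroxide per diester is biased towards the mono-acid because its barium salt precipitates from methanol and is withdrawn from further hydrolysis; no stereocentre is involved.

**Step 3**
Reactants: 4 14-methoxy-14-oxotetradecanoic acid
Product: 6 methyl 14-[methoxy(methyl)amino]-14-oxotetradecanoate, via acyl imidazole 5 (not isolated)
Conditions: CDI (1.1 equiv), CH2Cl2, rt, 1 h; then MeNH(OMe)·HCl (1.2 equiv), rt, 12 h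
Reagents that add atoms: N,O-dimethylhydroxylamine hydrochloride, CNOC.Cl
Why: Amide formation through the acyl imidazole activates only the free acid and leaves the methyl ester untouched; no stereocentre is involved.

**Step 4**
Reactants: 6 methyl 14-[methoxy(methyl)amino]-14-oxotetradecanoate; 7 isopropenylmagnesium bromide
Product: 9 methyl 15-methyl-14-oxohexadec-15-enoate, via bromomagnesium hemiaminal chelate 8 (not isolated)
Conditions: Grignard reagent (1.3 equiv, 0.5 M in THF), THF, −20 to 0 °C, 2 h; inverse quench into cold 1 M HCl; trace BHT on concentration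
Reagents that add atoms: none
Why: Weinreb ketone synthesis, in which the chelated tetrahedral adduct stops at single addition and the N-methoxy-N-methylamide out-competes the remote methyl ester at low temperature; the acidic inverse quench keeps the released amine from adding to the enone, and the adduct's racemic carbinol centre disappears on collapse to the ketone.

**Step 5**
Reactants: 9 methyl 15-methyl-14-oxohexadec-15-enoate; 10 1-nitrohexane
Product: 11 methyl 15-methyl-17-nitro-14-oxodocosanoate
Conditions: DBU (0.3 equiv), MeCN, nitroalkane in excess (3 equiv), slow addition of the enone at 0 °C, then rt, 12 h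
Reagents that add atoms: none
Why: Michael addition of the DBU-generated nitronate to the unhindered terminal CH2 of the isopropenyl ketone forms the C16–C17 bond, with excess nitroalkane suppressing double addition; the two new stereocentres (C15 by protonation, C17) form as a diastereomer mixture that is of no consequence because both carbons become furan sp2 centres.

**Step 6**
Reactants: 11 methyl 15-methyl-17-nitro-14-oxodocosanoate
Product: 13 methyl 15-methyl-14,17-dioxodocosanoate, via sodium nitronate 12 (not isolated)
Conditions: NaOMe (1.05 equiv), MeOH, 0 °C, 15 min; then added to aq. TiCl3 (4 equiv)/NH4OAc (12 equiv), pH 5–6, argon, rt, 1 h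
Reagents that add atoms: water, O
Why: Reductive Nef reaction, in which trivalent titanium cleaves the N–O bonds of the nitronate to an imine that hydrolyses at buffered pH to the ketone, conditions that tolerate the ester and the existing ketone; the remaining C15 centre stays racemic.

**Step 7**
Reactants: 13 methyl 15-methyl-14,17-dioxodocosanoate
Product: 14 methyl 13-(3-methyl-5-pentylfuran-2-yl)tridecanoate
Conditions: p-TsOH·H2O (0.1 equiv), toluene, reflux, Dean–Stark, argon, 2 h
Reagents that add atoms: none
Why: Paal–Knorr furan synthesis, in which acid-catalysed cyclodehydration of the 1,4-diketone gives the 2,3,5-trisubstituted furan with C14 carrying the ester chain, C15 the methyl and C17 the pentyl group; the last stereocentre is erased.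

**Step 8**
Reactants: 14 methyl 13-(3-methyl-5-pentylfuran-2-yl)tridecanoate
Product: 16 13-(3-methyl-5-pentylfuran-2-yl)tridecanoic acid, via lithium carboxylate 15 (not isolated)
Conditions: LiOH·H2O (3 equiv), THF/MeOH/H2O 3:1:1, rt, 6 h, argon, dark; then 1 M HCl to pH 3–4, 0 °C
Reagents that add atoms: lithium hydroxide, [Li+].[OH-]
Why: Ester saponification under basic conditions, to which the electron-rich furan is inert, followed by brief cold acidification to spare the acid- and air-sensitive furan; no stereocentre is involved.

**Compound list**
1 | tetradecanedioic acid | OC(=O)CCCCCCCCCCCCC(=O)O | starting material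
2 | dimethyl tetradecanedioate | COC(=O)CCCCCCCCCCCCC(=O)OC | intermediate
3 | barium bis(14-methoxy-14-oxotetradecanoate) | COC(=O)CCCCCCCCCCCCC(=O)[O-].COC(=O)CCCCCCCCCCCCC(=O)[O-].[Ba+2] | intermediate
4 | 14-methoxy-14-oxotetradecanoic acid (monomethyl tetradecanedioate) | COC(=O)CCCCCCCCCCCCC(=O)O | intermediate
5 | methyl 14-(1H-imidazol-1-yl)-14-oxotetradecanoate | COC(=O)CCCCCCCCCCCCC(=O)n1ccnc1 | intermediate
6 | methyl 14-[methoxy(methyl)amino]-14-oxotetradecanoate | COC(=O)CCCCCCCCCCCCC(=O)N(C)OC | intermediate
7 | isopropenylmagnesium bromide | CC(=C)[Mg]Br | starting material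
8 | bromomagnesium alkoxide of methyl 14-hydroxy-14-[methoxy(methyl)amino]-15-methylhexadec-15-enoate (racemic) | COC(=O)CCCCCCCCCCCCC(O[Mg]Br)(C(C)=C)N(C)OC | intermediate
9 | methyl 15-methyl-14-oxohexadec-15-enoate | COC(=O)CCCCCCCCCCCCC(=O)C(C)=C | intermediate
10 | 1-nitrohexane | CCCCCC[N+](=O)[O-] | starting material
11 | methyl 15-methyl-17-nitro-14-oxodocosanoate (racemic, diastereomer mixture) | COC(=O)CCCCCCCCCCCCC(=O)C(C)CC(CCCCC)[N+](=O)[O-] | intermediate
12 | sodium nitronate of 11 (racemic at C15) | COC(=O)CCCCCCCCCCCCC(=O)C(C)CC(CCCCC)=[N+]([O-])[O-].[Na+] | intermediate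
13 | methyl 15-methyl-14,17-dioxodocosanoate (racemic) | COC(=O)CCCCCCCCCCCCC(=O)C(C)CC(=O)CCCCC | intermediate
14 | methyl 13-(3-methyl-5-pentylfuran-2-yl)tridecanoate | CCCCCc1cc(C)c(CCCCCCCCCCCCC(=O)OC)o1 | intermediate
15 | lithium 13-(3-methyl-5-pentylfuran-2-yl)tridecanoate | CCCCCc1cc(C)c(CCCCCCCCCCCCC(=O)[O-])o1.[Li+] | intermediate
16 | 13-(3-methyl-5-pentylfuran-2-yl)tridecanoic acid (achiral) | CCCCCc1cc(C)c(CCCCCCCCCCCCC(=O)O)o1 | target

**Totals**
Total step count: 8. Longest linear sequence: 8 steps (1 to 16; 7 and 10 are purchased).

**Three steps most likely to fail, each with a fallback**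

Step 4 (Grignard over-addition at the ester, or loss of the reactive enone). The fallback sets out from 4 and comes back at 9. BH3·SMe2 in THF (0 °C to rt) reduces only the free acid of 4 to methyl 14-hydroxytetradecanoate F1. Swern oxidation gives methyl 14-oxotetradecanoate F2. Reagent 7 then adds to the aldehyde at −78 °C, where the ester is inert, to give methyl 14-hydroxy-15-methylhexadec-15-enoate F3. Dess–Martin periodinane in CH2Cl2 oxidises this allylic alcohol to 9.

Step 5 (double addition of the primary nitroalkane, or base-induced polymerisation of 9). The fallback sets out from 9 and comes back at 13, bypassing 11 and step 6. It is a Stetter reaction of hexanal (CCCCCC=O) with 9, catalysed by 3-benzyl-5-(2-hydroxyethyl)-4-methylthiazolium chloride and Et3N in EtOH at 80 °C. The catalytically generated acyl anion equivalent adds once to the terminal CH2 and delivers the 1,4-diketone 13 directly. No new compound lies on this path (none F0).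

Step 6 (the reduced nitrogen condensing with the γ-ketone to pyrroline or pyrrole by-products, or incomplete Nef). The fallback sets out from 11 and comes back at 14. The C14 ketone is first masked with 1,2-bis(trimethylsilyloxy)ethane and catalytic TMSOTf (CH2Cl2, −78 to −20 °C), giving methyl 13-[2-(4-nitrononan-2-yl)-1,3-dioxolan-2-yl]tridecanoate F4. An oxidative Nef on its nitronate (NaOMe, MeOH; then KMnO4/MgSO4, H2O, 0 °C) gives methyl 13-[2-(4-oxononan-2-yl)-1,3-dioxolan-2-yl]tridecanoate F5. p-TsOH in wet acetone, then toluene at reflux, removes the dioxolane and closes the furan in one operation to 14.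

**Further compounds**
F1 | step 4 | methyl 14-hydroxytetradecanoate | COC(=O)CCCCCCCCCCCCCO
F2 | step 4 | methyl 14-oxotetradecanoate | COC(=O)CCCCCCCCCCCCC=O
F3 | step 4 | methyl 14-hydroxy-15-methylhexadec-15-enoate (racemic) | COC(=O)CCCCCCCCCCCCC(O)C(C)=C
F0 | step 5 | none | none
F4 | step 6 | methyl 13-[2-(4-nitrononan-2-yl)-1,3-dioxolan-2-yl]tridecanoate (racemic, diastereomer mixture) | COC(=O)CCCCCCCCCCCCC1(OCCO1)C(C)CC(CCCCC)[N+](=O)[O-]
F5 | step 6 | methyl 13-[2-(4-oxononan-2-yl)-1,3-dioxolan-2-yl]tridecanoate (racemic) | COC(=O)CCCCCCCCCCCCC1(OCCO1)C(C)CC(=O)CCCCC
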